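3 questions stand on the flasks below, and the earlier runs are the ground for answering them.

| flask | J | Z | X | remark | time |
|---|---|---|---|---|---|
| Sunday's | 0.050 M | 0.54 mM | 0.13 mM | run made earlier |  |
| Tuesday's | 0.050 M | 3.6 mM | 0.13 mM | run made earlier |  |
| Wednesday's | 0.035 M | 1.2 mM | 0.13 mM | run made earlier |  |
| south | 0.050 M | 1.2 mM | 0.13 mM |  | 20 min |
| east | 0.20 M | 0.80 mM | 0.13 mM |  | 20 min |
| north-east | 0.050 M | 1.2 mM | 0.50 mM |  | 20 min |
| north-west | 0.012 M | 5.0 mM | 0.25 mM |  | 20 min |

| run | time / min | E / % |
|---|---|---|
| Sunday's | 2.50 | 2.2 |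
| Sunday's | 8.00 | 5.9 |
| Sunday's | 12.0 | 7.0 |
| Sunday's | 20.0 | 8.2 |
| Tuesday's | 1.50 | 13.2 |
| Tuesday's | 4.00 | 24.2 |
| Tuesday's | 8.00 | 30.6 |
| Tuesday's | 20.0 | 30.1 |
| Wednesday's | 5.00 | 11.7 |
| Wednesday's | 10.0 | 17.3 |
| Wednesday's | 15.0 | 20.0 |
| Wednesday's | 20.0 | 21.1 |

(each reading ± 0.3 percentage points)

* the flasks put in order of amount of E, in percent of the J charged, best first, at 20 min (south / east / north-east / north-west)
* the amount of E, in percent of the J charged of the flask you put first, at 20 min
* the amount of E, in percent of the J charged of the flask you put last, at 20 min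

- the earlier runs were read with a standard deviation of 0.3 percentage points

The ledger opens with X, which every flask charges below Z. Tuesday's first slope reads 10.0 times Sunday's, with the scatter of those points, against 6.67 for the Z charged and 8.46 for Z less X. So the first entry is taken to be: each X removes one Z, with X as the limiting reagent of that pair. The second entry is the live share of the Z charge, one minus X over Z: 89.2% in south, 83.8% in east, 58.3% in north-east, 95.0% in north-west.

The third entry sets live Z against J. North-west holds live Z equal to 39.6% of its J charge, and this fraction is the catalyst ratio. Sunday's 0.820%, Wednesday's 3.06% and Tuesday's 6.94% read 8.2%, 21.1% and 30.1% of E at their last points. J enters the ratio on Wednesday's evidence: with less J, the last reading of that run stands above the 18.0% that a line in the logarithm of live Z gives from Sunday and Tuesday.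

A line in the logarithm of the ratio between Sunday and Wednesday puts south, at 2.14%, near 17.6%, and north-east, at 1.40%, near 13.4%. Wednesday and Tuesday carry north-west to about 49.2%. East, at 0.335%, lies below Sunday, where a power law through Sunday and Wednesday gives a rough 4.31%. This reckoning therefore commits to north-west, south, north-east, east.

The forecast, reading “X removing an equal amount of Z”, gave north-west > south > north-east > east, with 32% and 9.5%, the same order but different ends from this reckoning's 49.2% and 4.31%.

The flasks give north-west > south > north-east > east, with 46.9% first and 5.63% last.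

    E + Z ⇌ Q + Z, rate k1*[Z]*[E] forward; the back reaction follows from the equilibrium constant (K = 0.300, k = 620 L mol⁻¹ min⁻¹)
    Z + X → D (k = 20000 L mol⁻¹ min⁻¹)
    2 J → G (k = 2.60 L mol⁻¹ min⁻¹)
    Q + Z ⇌ J + Z, rate k4*[Z]*[Q] forward; the back reaction follows from the equilibrium constant (k = 58.0 L mol⁻¹ min⁻¹)
    J + Z ⇌ E + Z, rate k5*[J]*[Z] forward; the back reaction follows from the equilibrium constant (K = 2.10, k = 11.0 L mol⁻¹ min⁻¹)

North-west, at a catalyst ratio of 39.6%, holds 46.9% of E against the 49.2% reckoned. A second flask, like north-west but with 0.030 M of J, has a ratio of 15.8%. The Wednesday–Tuesday line gives it 39.1%, and it holds 38.2%. North-west has not come to rest: at 200 min Z still stands at 95.0%, but J has moved from 21.5% to 13.3%, G from 17.6% to 49.5%, and E from 46.9% down to 28.6%.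

The numbers in the tables were computed on assumed constants; noise was put on by code.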